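The cyclopentenone (prostanoid numbering: C1 ester carbon, ring C8–C12) is disconnected between the ketone carbon C9 and the bromine-bearing alkene carbon C10. The key step exploits the α-bromoenone unit C9(=O)–C10(Br)=C11 of the five-membered ring: in an acyclic gem-dibromoalkene that also holds C9 as a Weinreb amide, bromine–lithium exchange gives a 1-bromo-1-lithioalkene that acylates itself, creating ring, enone and C–Br bond in one operation. The precursor's only stereocentre, the C12 carbinol, is made from (S)-malic acid by self-regeneration of stereocentres. The acetoxylated side chain is then added by an anti-selective boron aldol reaction on the ring (C7, C8) and acetylation.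

Key step: step 8

Remark: compounds 1, 3, 16 and 17 are taken as commercial; reagents that only lend atoms (pivalaldehyde, silyl donors, CBr4 and so on) are named on the reagent lines and not numbered.

Step 1
Reactants: 1 (Z)-oct-2-en-1-ol
Product: 2 (Z)-1-bromooct-2-ene
Conditions: CBr4, PPh3, CH2Cl2, 0 °C
Reagents that add atoms: carbon tetrabromide BrC(Br)(Br)Br
Why: Appel bromination: SN2 displacement of the oxyphosphonium leaving group at the primary allylic carbon should give the bromide without touching the Z double bond.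

Step 2
Reactants: 3 (S)-malic acid
Product: 4 2-[(2S,4S)-2-tert-butyl-5-oxo-1,3-dioxolan-4-yl]acetic acid (cis)
Conditions: t-BuCHO, TsOH (cat.), H2SO4 (cat.), pentane, reflux (Dean–Stark); crystallization
Reagents that add atoms: pivalaldehyde CC(C)(C)C=O
Why: Acid-catalysed acetalization of the α-hydroxy acid unit with removal of water should give mainly the cis dioxolanone, whose new acetal centre (2S) is set by the malic stereocentre under thermodynamic control and is purified by crystallization.

Step 3
Reactants: 4 2-[(2S,4S)-2-tert-butyl-5-oxo-1,3-dioxolan-4-yl]acetic acid, 2 (Z)-1-bromooct-2-ene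
Product: 6 2-[(2S,4S)-2-tert-butyl-4-[(Z)-oct-2-enyl]-5-oxo-1,3-dioxolan-4-yl]acetic acid, via dilithium enolate carboxylate 5 (not isolated)
Conditions: LiN(SiMe3)2 (2.1 equiv), THF, −78 °C; 2, −78 → −20 °C; aq. HCl
Reagents that add atoms: none
Why: Enolate alkylation under self-regeneration of stereocentres: the tert-butyl group on the acetal carbon shields one face of the ring enolate, so the allylic bromide should enter trans to it in an SN2 reaction, which sets the quaternary C12 with overall retention of the malic configuration and keeps the Z alkene.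

Step 4
Reactants: 6 2-[(2S,4S)-2-tert-butyl-4-[(Z)-oct-2-enyl]-5-oxo-1,3-dioxolan-4-yl]acetic acid
Product: 8 (4S)-4-hydroxy-4-[(Z)-oct-2-enyl]oxolan-2-one, via dihydroxy acid 7 (not isolated)
Conditions: NaOEt (1.0 equiv), NaBH4, EtOH, 0 °C → rt; then 2 M HCl, rt
Reagents that add atoms: none
Why: Chemoselective NaBH4 reduction: the activated acylal-type lactone carbonyl (C11) is reduced while the carboxylate is inert, the hemiacetal loses pivalaldehyde (reduced to neopentyl alcohol), and acidification lactonizes the C9 acid onto the primary hydroxyl; C12 is not touched.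

Step 5
Reactants: 8 (4S)-4-hydroxy-4-[(Z)-oct-2-enyl]oxolan-2-one
Product: 10 (3S,5Z)-N-methoxy-N-methyl-3-(trimethylsilyloxy)-3-[(trimethylsilyloxy)methyl]undec-5-enamide, via diol amide 9 (not isolated)
Conditions: MeNHOMe·HCl, i-PrMgCl, THF, −20 → 0 °C; aqueous work-up; crude 9, N-(trimethylsilyl)imidazole, CH2Cl2, rt
Reagents that add atoms: N,O-dimethylhydroxylamine hydrochloride CNOC.Cl; N-(trimethylsilyl)imidazole C[Si](C)(C)n1ccnc1
Why: Lactone aminolysis with the magnesium amide of N,O-dimethylhydroxylamine gives the Weinreb amide, and immediate silylation of both hydroxyls with the powerful silyl donor blocks relactonization.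

Step 6
Reactants: 10 (3S,5Z)-N-methoxy-N-methyl-3-(trimethylsilyloxy)-3-[(trimethylsilyloxy)methyl]undec-5-enamide
Product: 11 (3S,5Z)-3-formyl-N-methoxy-N-methyl-3-(trimethylsilyloxy)undec-5-enamide
Conditions: (COCl)2, DMSO, CH2Cl2, −78 → −40 °C; Et3N, −78 → 0 °C
Reagents that add atoms: none
Why: Swern oxidation run directly on the silyl ether: the chlorosulfonium salt converts only the unhindered primary trimethylsilyl ether into the alkoxysulfonium ion, which gives the aldehyde with Et3N, while the tertiary silyl ether is too hindered to react and the quaternary α-carbon cannot epimerize.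

Step 7
Reactants: 11 (3S,5Z)-3-formyl-N-methoxy-N-methyl-3-(trimethylsilyloxy)undec-5-enamide
Product: 12 (3S,5Z)-3-(2,2-dibromoethenyl)-N-methoxy-N-methyl-3-(trimethylsilyloxy)undec-5-enamide
Conditions: CBr4, PPh3, Et3N, CH2Cl2, 0 °C
Reagents that add atoms: carbon tetrabromide BrC(Br)(Br)Br
Why: Ramirez dibromo-olefination (first stage of the Corey–Fuchs sequence): the ylide Ph3P=CBr2 converts the hindered aldehyde into the gem-dibromoalkene, with Et3N buffering the acid that would cleave the silyl ether.

Step 8
Reactants: 12 (3S,5Z)-3-(2,2-dibromoethenyl)-N-methoxy-N-methyl-3-(trimethylsilyloxy)undec-5-enamide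
Product: 15 (4S)-2-bromo-4-[(Z)-oct-2-enyl]-4-(trimethylsilyloxy)cyclopent-2-en-1-one, via lithium carbenoid 13 (not isolated), via tetrahedral intermediate 14 (not isolated)
Conditions: n-BuLi (1.0 equiv, slow addition), THF/Et2O/pentane (4:1:1), −110 → −95 °C; AcOH in THF, −95 °C → rt
Reagents that add atoms: none
Why: n-BuLi should exchange the bromine cis to C12 (pre-coordination to the Weinreb amide and silyloxy oxygens; any trans-lithio isomer equilibrates by degenerate Br/Li exchange with unreacted 12 and only the cis-lithio carbenoid can close), giving a 1-bromo-1-lithioalkene whose sp2 carbon C10 adds to the amide carbonyl C9; the chelated N-methoxy-N-methyl tetrahedral intermediate survives until the acidic quench and then collapses to the ketone. The closest known reaction type is the Parham-type anionic cyclization of alkenyllithiums onto Weinreb amides, combined with the acylation of 1-halo-1-lithioalkene carbenoids made from gem-dibromoalkenes. The five-membered ring closes in a 5-exo-trig mode at the carbonyl, with the C10=C11 double bond ending inside the ring. No stereocentre is formed; C12 is not touched and the Z alkene is inert. The step needs halogen–lithium exchange to outrun addition of n-BuLi to the amide and deprotonation at C8, which the activated gem-dibromide should secure at −110 °C, and ring closure to outrun Fritsch–Buttenberg–Wiechell rearrangement of the carbenoid, which the intramolecular five-membered trajectory should secure. One operation thus delivers ring, enone and the C10 bromine at the correct oxidation level.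

Step 9
Reactants: 16 (4-carboxybutyl)triphenylphosphonium bromide, 17 (tert-butyldimethylsilyloxy)acetaldehyde
Product: 19 (Z)-7-(tert-butyldimethylsilyloxy)hept-5-enoic acid, via ylide carboxylate 18 (not isolated)
Conditions: NaN(SiMe3)2 (2.1 equiv), THF, 0 °C; 17, −78 °C → rt; aq. HCl (pH 4)
Reagents that add atoms: none
Why: Wittig olefination: the non-stabilized ylide under lithium-free conditions should add to the aldehyde under kinetic control to give the Z alkene (later C5=C6).

Step 10
Reactants: 19 (Z)-7-(tert-butyldimethylsilyloxy)hept-5-enoic acid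
Product: 20 methyl (Z)-7-hydroxyhept-5-enoate
Conditions: HCl (cat., from AcCl), MeOH, rt
Reagents that add atoms: methanol CO
Why: Fischer esterification; the same acidic methanol cleaves the primary silyl ether and frees the allylic alcohol.

Step 11
Reactants: 20 methyl (Z)-7-hydroxyhept-5-enoate
Product: 21 methyl (Z)-7-oxohept-5-enoate
Conditions: MnO2, CH2Cl2, rt, dark; used at once
Reagents that add atoms: none
Why: Oxidation of the allylic alcohol with MnO2 under neutral conditions should give the enal without Z to E isomerization, provided it is used at once.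

Step 12
Reactants: 15 (4S)-2-bromo-4-[(Z)-oct-2-enyl]-4-(trimethylsilyloxy)cyclopent-2-en-1-one, 21 methyl (Z)-7-oxohept-5-enoate
Product: 24 methyl (5Z,7S)-7-[(1R,5S)-3-bromo-5-hydroxy-5-[(Z)-oct-2-enyl]-2-oxocyclopent-3-en-1-yl]-7-hydroxyhept-5-enoate, via boron dienolate 22 (not isolated), via boron aldolate 23 (not isolated)
Conditions: (c-C6H11)2BCl, i-Pr2NEt, Et2O, −78 → 0 °C; 21, −78 °C; MeOH, then citric acid, 0 °C → rt
Reagents that add atoms: none
Why: Boron aldol addition through a Zimmerman–Traxler chair: the ring-fixed E(O) boron dienolate should give the anti aldol, and the aldehyde should reach C8 on the ring face of the C12 oxygen, anti to the octenyl methylene (as electrophiles add syn to oxygen in 5-alkyl-5-oxy-cyclopentadienes), which sets C8 (R) and C7 (S); acidic methanolysis then cleaves the boron aldolate and the silyl ether.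

Step 13
Reactants: 24 methyl (5Z,7S)-7-[(1R,5S)-3-bromo-5-hydroxy-5-[(Z)-oct-2-enyl]-2-oxocyclopent-3-en-1-yl]-7-hydroxyhept-5-enoate
Product: 25 methyl (5Z,7S)-7-acetoxy-7-[(1R,5S)-3-bromo-5-hydroxy-5-[(Z)-oct-2-enyl]-2-oxocyclopent-3-en-1-yl]hept-5-enoate (target)
Conditions: Ac2O, pyridine, CH2Cl2, 0 °C
Reagents that add atoms: acetic anhydride CC(=O)OC(C)=O
Why: Acylation with Ac2O and pyridine without a nucleophilic catalyst should acetylate only the secondary allylic C7 hydroxyl, the tertiary C12 hydroxyl being inert, and the low temperature and weak base should avoid β-elimination of the acetate.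

Compound list
1 | (Z)-oct-2-en-1-ol | OC/C=C\CCCCC | starting material
2 | (Z)-1-bromooct-2-ene | BrC/C=C\CCCCC | intermediate
3 | (S)-malic acid | O[C@@H](CC(=O)O)C(=O)O | starting material
4 | 2-[(2S,4S)-2-tert-butyl-5-oxo-1,3-dioxolan-4-yl]acetic acid | CC(C)(C)[C@H]1O[C@@H](CC(=O)O)C(=O)O1 | intermediate
5 | dilithium salt of 4 (ring enolate and carboxylate) | CC(C)(C)[C@H]1OC(CC(=O)O[Li])=C(O[Li])O1 | intermediate
6 | 2-[(2S,4S)-2-tert-butyl-4-[(Z)-oct-2-enyl]-5-oxo-1,3-dioxolan-4-yl]acetic acid | CC(C)(C)[C@H]1O[C@](CC(=O)O)(C/C=C\CCCCC)C(=O)O1 | intermediate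
7 | (3S,5Z)-3-hydroxy-3-(hydroxymethyl)undec-5-enoic acid | OC(=O)C[C@@](O)(C/C=C\CCCCC)CO | intermediate
8 | (4S)-4-hydroxy-4-[(Z)-oct-2-enyl]oxolan-2-one | O=C1C[C@@](O)(C/C=C\CCCCC)CO1 | intermediate
9 | (3S,5Z)-3-hydroxy-3-(hydroxymethyl)-N-methoxy-N-methylundec-5-enamide | CON(C)C(=O)C[C@@](O)(C/C=C\CCCCC)CO | intermediate
10 | (3S,5Z)-N-methoxy-N-methyl-3-(trimethylsilyloxy)-3-[(trimethylsilyloxy)methyl]undec-5-enamide | CON(C)C(=O)C[C@@](O[Si](C)(C)C)(C/C=C\CCCCC)CO[Si](C)(C)C | intermediate
11 | (3S,5Z)-3-formyl-N-methoxy-N-methyl-3-(trimethylsilyloxy)undec-5-enamide | CON(C)C(=O)C[C@@](O[Si](C)(C)C)(C/C=C\CCCCC)C=O | intermediate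
12 | (3S,5Z)-3-(2,2-dibromoethenyl)-N-methoxy-N-methyl-3-(trimethylsilyloxy)undec-5-enamide | CON(C)C(=O)C[C@@](O[Si](C)(C)C)(C/C=C\CCCCC)C=C(Br)Br | intermediate
13 | 1-bromo-1-lithioalkene from 12 (lithium cis to C12) | CON(C)C(=O)C[C@@](O[Si](C)(C)C)(C/C=C\CCCCC)/C=C(/Br)[Li] | intermediate
14 | lithium alkoxide of the cyclic N-methoxy-N-methyl hemiaminal (C9 configuration open) | CON(C)C1(O[Li])C[C@@](O[Si](C)(C)C)(C/C=C\CCCCC)C=C1Br | intermediate
15 | (4S)-2-bromo-4-[(Z)-oct-2-enyl]-4-(trimethylsilyloxy)cyclopent-2-en-1-one | O=C1C[C@@](O[Si](C)(C)C)(C/C=C\CCCCC)C=C1Br | intermediate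
16 | (4-carboxybutyl)triphenylphosphonium bromide | OC(=O)CCCC[P+](c1ccccc1)(c1ccccc1)c1ccccc1.[Br-] | starting material
17 | (tert-butyldimethylsilyloxy)acetaldehyde | CC(C)(C)[Si](C)(C)OCC=O | starting material
18 | sodium 5-(triphenylphosphoranylidene)pentanoate | [Na+].[O-]C(=O)CCCC=P(c1ccccc1)(c1ccccc1)c1ccccc1 | intermediate
19 | (Z)-7-(tert-butyldimethylsilyloxy)hept-5-enoic acid | CC(C)(C)[Si](C)(C)OC/C=C\CCCC(=O)O | intermediate
20 | methyl (Z)-7-hydroxyhept-5-enoate | COC(=O)CCC/C=C\CO | intermediate
21 | methyl (Z)-7-oxohept-5-enoate | COC(=O)CCC/C=C\C=O | intermediate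
22 | dicyclohexylboron dienolate of 15 (O–B on C9, C8=C9) | CCCCC/C=C\C[C@@]1(O[Si](C)(C)C)C=C(Br)C(OB(C2CCCCC2)C2CCCCC2)=C1 | intermediate
23 | dicyclohexylboron aldolate (boron on the C7 oxygen) of the silyl-protected anti aldol | CCCCC/C=C\C[C@@]1(O[Si](C)(C)C)C=C(Br)C(=O)[C@@H]1[C@H](/C=C\CCCC(=O)OC)OB(C1CCCCC1)C1CCCCC1 | intermediate
24 | methyl (5Z,7S)-7-[(1R,5S)-3-bromo-5-hydroxy-5-[(Z)-oct-2-enyl]-2-oxocyclopent-3-en-1-yl]-7-hydroxyhept-5-enoate | CCCCC/C=C\C[C@@]1(O)C=C(Br)C(=O)[C@@H]1[C@H](/C=C\CCCC(=O)OC)O | intermediate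
25 | methyl (5Z,7S)-7-acetoxy-7-[(1R,5S)-3-bromo-5-hydroxy-5-[(Z)-oct-2-enyl]-2-oxocyclopent-3-en-1-yl]hept-5-enoate | CCCCC/C=C\C[C@@]1(O)C=C(Br)C(=O)[C@@H]1[C@H](/C=C\CCCC(=O)OC)OC(C)=O | target

Total step count: 13.
Longest linear sequence: 9 steps (steps 2 to 8, then 12 and 13, from (S)-malic acid).

Steps most likely to fail

Step 8 (key ring closure). The exchange may take place at the bromine trans to C12 without equilibration, or the carbenoid may rearrange to the alkyne or be protonated before it reaches the amide. Fallback: setting out from aldehyde 11, a Stork–Zhao olefination ([Ph3PCH2I]I, NaN(SiMe3)2, THF, −78 °C) would give the (Z)-vinyl iodide F1. Iodine–lithium exchange (t-BuLi, −100 °C) goes with retention, and the configurationally stable alkenyllithium, which has no carbenoid character, would close the same C9–C10 bond on the Weinreb amide to give the bromine-free cyclopentenone F2. Nucleophilic epoxidation (H2O2, NaOH, MeOH, 0 °C), selective for the enone over the isolated alkene, would give the epoxy ketone F3. Bromide opening at C10 followed by dehydration (LiBr, AcOH, THF) would then install the bromine and rejoin the route at 15.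

Step 12 (aldol). The π-facial discrimination at C8 may be poor (entry on the face of the octenyl chain), the anti preference may erode, or the amine salt may isomerize the Z enal 21. Fallback: setting out from 15, TMSOTf and i-Pr2NEt would give the silyl dienol ether F4, which is freed from amine before use. A Mukaiyama aldol addition to 21 (BF3·OEt2, CH2Cl2, −78 °C) then runs through an open transition state in which the bulky Lewis acid–aldehyde complex must pass the C12 substituents, which should raise the preference for the oxygen face. Citric acid in MeOH would cleave the silyl groups and rejoin the route at 24.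

Step 13 (acetylation). Base may induce β-elimination of acetic acid from the β-acetoxy ketone to the cross-conjugated dienone, or acetyl may be transferred to the tertiary hydroxyl. Fallback: setting out from 15 and 21, the aldol of step 12 is worked up without acid (MeOH, pH 7 buffer) so that the silyl ether stays, giving the silyl-protected aldol F5. Acetylation with AcCl and 2,6-lutidine at −78 °C would give the silyl-protected acetate F6, in which the tertiary oxygen is blocked. The silyl group is then removed last under acidic conditions (HF·pyridine, THF, 0 °C), so that the finished target 25 never meets base.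

Further compounds
F1 | step 8 | (3S,5Z)-3-[(Z)-2-iodoethenyl]-N-methoxy-N-methyl-3-(trimethylsilyloxy)undec-5-enamide | CON(C)C(=O)C[C@@](O[Si](C)(C)C)(C/C=C\CCCCC)/C=C\I
F2 | step 8 | (4S)-4-[(Z)-oct-2-enyl]-4-(trimethylsilyloxy)cyclopent-2-en-1-one | O=C1C[C@@](O[Si](C)(C)C)(C/C=C\CCCCC)C=C1
F3 | step 8 | 4-[(Z)-oct-2-enyl]-4-(trimethylsilyloxy)-6-oxabicyclo[3.1.0]hexan-2-one (C4 as in 15, epoxide carbons open) | O=C1C[C@@](O[Si](C)(C)C)(C/C=C\CCCCC)C2OC12
F4 | step 12 | silyl dienol ether of 15: 2-bromo-1,4-bis(trimethylsilyloxy)-4-[(Z)-oct-2-enyl]cyclopenta-1,3-diene numbered from the enol carbon (C12 as in 15) | CCCCC/C=C\C[C@@]1(O[Si](C)(C)C)C=C(Br)C(O[Si](C)(C)C)=C1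
F5 | step 13 | methyl (5Z,7S)-7-[(1R,5S)-3-bromo-5-[(Z)-oct-2-enyl]-2-oxo-5-(trimethylsilyloxy)cyclopent-3-en-1-yl]-7-hydroxyhept-5-enoate | CCCCC/C=C\C[C@@]1(O[Si](C)(C)C)C=C(Br)C(=O)[C@@H]1[C@H](/C=C\CCCC(=O)OC)O
F6 | step 13 | methyl (5Z,7S)-7-acetoxy-7-[(1R,5S)-3-bromo-5-[(Z)-oct-2-enyl]-2-oxo-5-(trimethylsilyloxy)cyclopent-3-en-1-yl]hept-5-enoate | CCCCC/C=C\C[C@@]1(O[Si](C)(C)C)C=C(Br)C(=O)[C@@H]1[C@H](/C=C\CCCC(=O)OC)OC(C)=O
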